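All constants come from no measurement; no experiment stands behind them.

Two flasks have the same charges apart from protic impurity, at 0.0860 M against 0.034 M, and I want to reckon how far that difference reaches the target.

starting material 0.86 M; reagent 2.15 M (in portions, 4); second substrate 0.430 M; protic impurity 0.0860 M; time 5.0 d; the portions of reagent follow each other after 6.0 min, the first at the start

    starting material + reagent ⇌ target (K1 = 2.9 M⁻¹, k1 = 5.3 × 10⁻⁴ M⁻¹ s⁻¹)
    2 second substrate → self-condensation product (k2 = 3.4 × 10⁻⁴ M⁻¹ s⁻¹)
    starting material + protic impurity → quenched substrate (k3 = 0.0026 M⁻¹ s⁻¹)
    second substrate + reagent ⇌ second product (K4 = 0.35 M⁻¹, k4 = 4.9 × 10⁻⁵ M⁻¹ s⁻¹)

1. the state of affairs at 5.0 d: stopped, and by what, or still going (the reagent has run out first / it is still moving / forward and back rates have come level / all of the starting material has reacted)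
2. the target standing at 5.0 d, as a percentage of the starting material charged

The quench of starting material by protic impurity is irreversible, while target can fall back to starting material. So in the flask I count the impurity's share of starting material as lost, and call what remains the pool S:

S = 0.774 M

I set the second substrate aside. Let x be the target when forward and back rates are level, K = 2.9 M⁻¹ and C = 2.15 M the reagent charge:

x = K(S − x)(C − x), so x = 0.631 M

The ratio x/S = 81.5% is the held share f, the part of the pool standing as target at level rates. Free reagent is then R = C − x = 1.52 M.

Next I count lifetimes. The relaxation time of the target equilibrium, the inverse of the forward constant times R plus the back constant, is 0.281 h. The impurity's lifetime, taken at the lowest starting material I reckon, S − x, is 0.746 h. The run of 5.0 d is far longer than both and holds 161 of the longer one, so I expect the whole loss taken and the rates level.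

The neighbour flask has 0.0520 M more in its pool, and even the whole of that as target takes hardly any of R. So I take its held share to be close to f, and I expect the two flasks to differ in the pool that is shared. For the flask, f times the pool's fraction of the charge gives target at 73.4%.

The forecast says forward and back rates have come level, with target at 73.3%, and its first ground runs “Step 3 is fast and irreversible.”

The flask ends as forward and back rates have come level, with target at 73.3%, and the largest change in the share of a substrate, an intermediate or a product over the second half of the time is 0.024 percentage points. In the neighbour flask, f unchanged on the larger pool gives 78.3%, and that flask ends with target at 77.9%.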